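**Assumption:** the target (demethoxyubiquinone-10) has no stereogenic centre, so "single enantiomer" is read as the single all-E geometric isomer drawn; solanesol is the natural all-E nonaprenol.

## Retrosynthetic overview

1. Last step: aerobic para-oxidation of all-E 2-decaprenyl-6-methoxy-3-methylphenol to the quinone.
2. Key disconnection, C4'–C5' of the side chain: the α-sulfonyl allyl carbanion of an unprotected C5-sulfone phenol (a masked allyl anion; both allylic termini are electrophiles in their halide form) plus solanesyl bromide (C45, brings eight E-alkenes). The sulfone is removed in the same flask with PdCl2(dppp)/LiBHEt3.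
3. C5-sulfone phenol ⇐ ortho-C-allylation of sodium 2-methoxy-5-methylphenoxide (its single free ortho position fixes the ring pattern) with (E)-4-chloro-2-methylbut-2-enyl p-tolyl sulfone ⇐ isoprene + TsCl (sets the ninth E-alkene).
4. Ring order: no ring is built; the only ring is the benzene ring of 2-methoxy-5-methylphenol, turned into the quinone at the end.

## Route

Step 1
Reactants: 1 isoprene (2-methylbuta-1,3-diene); 2 p-toluenesulfonyl chloride
Product: 3 (E)-4-chloro-2-methylbut-2-en-1-yl p-tolyl sulfone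
Conditions: CuCl (2 mol%), Et3N·HCl (3 mol%), MeCN, 100 °C, sealed tube; recrystallise (EtOH) to the pure E isomer
Reagents that add atoms: none
Why: Copper-catalysed atom-transfer radical addition (Asscher–Vofsi, Kharasch type): the tosyl radical adds to C1 of isoprene to give the more substituted allyl radical, chlorine transfer at the unhindered terminus closes the 1,4-adduct, and the favoured crystalline E isomer (the future 2'E alkene) is purified by recrystallisation.

Step 2
Reactants: 3 (E)-4-chloro-2-methylbut-2-en-1-yl p-tolyl sulfone; 4 2-methoxy-5-methylphenol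
Product: 6 2-[(2E)-3-methyl-4-(p-tolylsulfonyl)but-2-en-1-yl]-6-methoxy-3-methylphenol, via sodium 2-methoxy-5-methylphenoxide 5 (not isolated)
Conditions: 4 (1.5 equiv), NaH (1.4 equiv), toluene, 0 °C to rt; then 3 (1.0 equiv), 70 °C
Reagents that add atoms: none
Why: Claisen–Kornblum C-alkylation of a tight sodium phenoxide ion pair in a non-polar solvent delivers the allyl group by SN2 (E geometry kept) to the only free ortho carbon, which lies between OH and CH3 and so fixes the quinone substitution pattern; phenoxide is too weak a base to touch the sulfone α-protons.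

Step 3
Reactants: 7 solanesol (all-E nonaprenol)
Product: 8 all-E solanesyl bromide
Conditions: PBr3 (0.4 equiv), pyridine (cat.), Et2O/hexane, –10 °C, dark; used crude at once
Reagents that add atoms: phosphorus tribromide, BrP(Br)Br
Why: SN2 displacement of the bromophosphite ester of a primary allylic alcohol at low temperature (pyridine scavenges HBr), the standard preparation of solanesyl bromide, leaves all eight E-alkenes untouched.

Step 4 (key step, one flask)
Reactants: 6 2-[(2E)-3-methyl-4-(p-tolylsulfonyl)but-2-en-1-yl]-6-methoxy-3-methylphenol; 8 all-E solanesyl bromide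
Product: 12 all-E 2-decaprenyl-6-methoxy-3-methylphenol, via dilithio dianion 9 (not isolated), via lithium phenoxide sulfone 10 (not isolated), via lithium decaprenylphenoxide 11 (not isolated)
Conditions: n-BuLi (2.05 equiv), THF, –78 °C; 8 (1.05 equiv), –78 to –20 °C; then PdCl2(dppp) (5 mol%; dppp = 1,3-bis(diphenylphosphino)propane), LiBHEt3 (3 equiv), 0 °C; AcOH, H2O
Reagents that add atoms: none
Why: Proposed new method: the α-sulfonyl allyl carbanion of dianion 9 is a masked allyl anion, so the C4' terminus (an electrophile in its halide form) attacks C1 of the allylic bromide by SN2 at the soft carbanion carbon and not at the hard lithium phenoxide oxygen; in the same flask zerovalent palladium ionises the allylic sulfone 10 and hydride from LiBHEt3 is delivered to C4', the π-allyl terminus remote from the bulky ortho-disubstituted arylmethyl group, which removes the transient C4' stereocentre and leaves the 2'E alkene in place (a π-allyl captured by the ortho phenoxide would give an allyl aryl ether that re-ionises under the same conditions); closest known reaction types are the Julia/Biellmann alkylation of O-protected prenylarene sulfones with solanesyl bromide and the separate PdCl2(dppp)/LiBHEt3 reductive desulfonylation of allylic sulfones.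

Step 5
Reactants: 12 all-E 2-decaprenyl-6-methoxy-3-methylphenol
Product: 13 all-E 2-decaprenyl-6-methoxy-3-methyl-1,4-benzoquinone (target)
Conditions: Co(salen) (10 mol%; salen = N,N'-bis(salicylidene)ethylenediamine dianion), O2 (1 atm), DMF/THF, rt, dark
Reagents that add atoms: dioxygen, O=O
Why: Co(salen)-mediated aerobic phenol oxidation: the cobalt superoxo species abstracts the phenolic hydrogen and oxygenates the free para position of this 2,3,6-trisubstituted phenol to the para-quinone, conditions under which isolated trisubstituted alkenes are inert.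

## Compound list

1 | isoprene (2-methylbuta-1,3-diene) | `C=CC(C)=C` | starting material
2 | p-toluenesulfonyl chloride | `Cc1ccc(cc1)S(=O)(=O)Cl` | starting material
3 | (E)-4-chloro-2-methylbut-2-en-1-yl p-tolyl sulfone | `Cc1ccc(cc1)S(=O)(=O)C/C(C)=C/CCl` | intermediate
4 | 2-methoxy-5-methylphenol | `COc1ccc(C)cc1O` | starting material
5 | sodium 2-methoxy-5-methylphenoxide | `COc1ccc(C)cc1[O-].[Na+]` | intermediate
6 | 2-[(2E)-3-methyl-4-(p-tolylsulfonyl)but-2-en-1-yl]-6-methoxy-3-methylphenol | `COc1ccc(C)c(C/C=C(\C)CS(=O)(=O)c2ccc(C)cc2)c1O` | intermediate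
7 | solanesol, (2E,6E,10E,14E,18E,22E,26E,30E)-3,7,11,15,19,23,27,31,35-nonamethylhexatriaconta-2,6,10,14,18,22,26,30,34-nonaen-1-ol | `OC/C=C(\C)CC/C=C(\C)CC/C=C(\C)CC/C=C(\C)CC/C=C(\C)CC/C=C(\C)CC/C=C(\C)CC/C=C(\C)CCC=C(C)C` | starting material
8 | all-E solanesyl bromide, (2E,6E,10E,14E,18E,22E,26E,30E)-1-bromo-3,7,11,15,19,23,27,31,35-nonamethylhexatriaconta-2,6,10,14,18,22,26,30,34-nonaene | `BrC/C=C(\C)CC/C=C(\C)CC/C=C(\C)CC/C=C(\C)CC/C=C(\C)CC/C=C(\C)CC/C=C(\C)CC/C=C(\C)CCC=C(C)C` | intermediate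
9 | dilithio dianion of 6 (lithium phenoxide and α-sulfonyl allyl carbanion at C4', 2'E) | `COc1ccc(C)c(C/C=C(\C)[CH-]S(=O)(=O)c2ccc(C)cc2)c1[O-].[Li+].[Li+]` | intermediate
10 | lithium 2-[(all-E)-4-(p-tolylsulfonyl)decaprenyl]-6-methoxy-3-methylphenoxide, racemic at C4' | `COc1ccc(C)c(C/C=C(\C)C(C/C=C(\C)CC/C=C(\C)CC/C=C(\C)CC/C=C(\C)CC/C=C(\C)CC/C=C(\C)CC/C=C(\C)CC/C=C(\C)CCC=C(C)C)S(=O)(=O)c2ccc(C)cc2)c1[O-].[Li+]` | intermediate
11 | lithium 2-[(all-E)-decaprenyl]-6-methoxy-3-methylphenoxide | `COc1ccc(C)c(C/C=C(\C)CC/C=C(\C)CC/C=C(\C)CC/C=C(\C)CC/C=C(\C)CC/C=C(\C)CC/C=C(\C)CC/C=C(\C)CC/C=C(\C)CCC=C(C)C)c1[O-].[Li+]` | intermediate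
12 | 2-[(2E,6E,10E,14E,18E,22E,26E,30E,34E)-3,7,11,15,19,23,27,31,35,39-decamethyltetraconta-2,6,10,14,18,22,26,30,34,38-decaen-1-yl]-6-methoxy-3-methylphenol | `COc1ccc(C)c(C/C=C(\C)CC/C=C(\C)CC/C=C(\C)CC/C=C(\C)CC/C=C(\C)CC/C=C(\C)CC/C=C(\C)CC/C=C(\C)CC/C=C(\C)CCC=C(C)C)c1O` | intermediate
13 | 2-[(2E,6E,10E,14E,18E,22E,26E,30E,34E)-3,7,11,15,19,23,27,31,35,39-decamethyltetraconta-2,6,10,14,18,22,26,30,34,38-decaen-1-yl]-6-methoxy-3-methyl-1,4-benzoquinone (CID25010748) | `COC1=CC(=O)C(C)=C(C/C=C(\C)CC/C=C(\C)CC/C=C(\C)CC/C=C(\C)CC/C=C(\C)CC/C=C(\C)CC/C=C(\C)CC/C=C(\C)CC/C=C(\C)CCC=C(C)C)C1=O` | target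

## Step count and risks

Total steps: 5. Longest linear sequence: 4 (steps 1, 2, 4, 5); step 3 is a one-step branch.

**Most likely to fail, first: step 4.** The dianion may alkylate on oxygen, the free phenoxide may hold up the π-allyl palladium intermediate, or hydride may go to C2' (alkene shift, E/Z loss) when both operations share one flask. The fallback is a stepwise, O-protected sequence that sets out from 6. Silylation (TBSCl, imidazole, DMF) gives tert-butyl{6-methoxy-3-methyl-2-[(2E)-3-methyl-4-(p-tolylsulfonyl)but-2-en-1-yl]phenoxy}dimethylsilane F4. n-BuLi (1.05 equiv, THF, –78 °C) gives the lithio sulfone monoanion F5, which is alkylated with 8 to the O-silylated 4'-(p-tolylsulfonyl)decaprenyl arene F6 (racemic at C4'), isolated and purified. PdCl2(dppp)/LiBHEt3 in THF at 0 °C then gives tert-butyl[2-(all-E-decaprenyl)-6-methoxy-3-methylphenoxy]dimethylsilane F7, and Bu4NF in THF comes back to the route at 12.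

**Second: step 2.** The phenoxide may give mainly the O-allyl ether or some para product. The fallback uses a regiodefined aryl metal and sets out from 4. Amine-directed ortho-bromination (t-BuNH2, Br2, toluene, –70 °C) gives 2-bromo-6-methoxy-3-methylphenol F1. n-BuLi (2.1 equiv, THF, –78 °C) gives lithium 2-lithio-6-methoxy-3-methylphenoxide F2, and CuBr·SMe2 turns it into the weakly basic arylcopper lithium 2-cuprio-6-methoxy-3-methylphenoxide F3. This is allylated by 3 at the primary allylic carbon, and aqueous work-up comes back to the route at 6.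

**Third: step 5.** Cobalt/O2 may cause oxidative coupling of the phenol or slow autoxidation of the polyene. The fallback replaces radical oxygenation by polar para-amination followed by mild oxidation, and sets out from 12. Azo coupling with commercial 4-nitrobenzenediazonium tetrafluoroborate (aq NaOH/THF, 0 °C) gives 2-(all-E-decaprenyl)-6-methoxy-3-methyl-4-[(E)-(4-nitrophenyl)diazenyl]phenol F8. Na2S2O4 cleaves it to 4-amino-2-(all-E-decaprenyl)-6-methoxy-3-methylphenol F9. FeCl3 in aq HCl/Et2O oxidises the aminophenol to the quinone imine, which hydrolyses and comes back to the route at 13.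

## Further compounds

F1 | step 2 | 2-bromo-6-methoxy-3-methylphenol | `COc1ccc(C)c(Br)c1O`
F2 | step 2 | lithium 2-lithio-6-methoxy-3-methylphenoxide | `COc1ccc(C)c([Li])c1[O-].[Li+]`
F3 | step 2 | lithium 2-cuprio-6-methoxy-3-methylphenoxide | `COc1ccc(C)c([Cu])c1[O-].[Li+]`
F4 | step 4 | tert-butyl{6-methoxy-3-methyl-2-[(2E)-3-methyl-4-(p-tolylsulfonyl)but-2-en-1-yl]phenoxy}dimethylsilane | `COc1ccc(C)c(C/C=C(\C)CS(=O)(=O)c2ccc(C)cc2)c1O[Si](C)(C)C(C)(C)C`
F5 | step 4 | lithio sulfone monoanion of F4 (carbanion at C4', 2'E) | `COc1ccc(C)c(C/C=C(\C)[CH-]S(=O)(=O)c2ccc(C)cc2)c1O[Si](C)(C)C(C)(C)C.[Li+]`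
F6 | step 4 | tert-butyl{2-[(all-E)-4-(p-tolylsulfonyl)decaprenyl]-6-methoxy-3-methylphenoxy}dimethylsilane, racemic at C4' | `COc1ccc(C)c(C/C=C(\C)C(C/C=C(\C)CC/C=C(\C)CC/C=C(\C)CC/C=C(\C)CC/C=C(\C)CC/C=C(\C)CC/C=C(\C)CC/C=C(\C)CCC=C(C)C)S(=O)(=O)c2ccc(C)cc2)c1O[Si](C)(C)C(C)(C)C`
F7 | step 4 | tert-butyl[2-(all-E-decaprenyl)-6-methoxy-3-methylphenoxy]dimethylsilane | `COc1ccc(C)c(C/C=C(\C)CC/C=C(\C)CC/C=C(\C)CC/C=C(\C)CC/C=C(\C)CC/C=C(\C)CC/C=C(\C)CC/C=C(\C)CC/C=C(\C)CCC=C(C)C)c1O[Si](C)(C)C(C)(C)C`
F8 | step 5 | 2-(all-E-decaprenyl)-6-methoxy-3-methyl-4-[(E)-(4-nitrophenyl)diazenyl]phenol | `COc1cc(/N=N/c2ccc(cc2)[N+](=O)[O-])c(C)c(C/C=C(\C)CC/C=C(\C)CC/C=C(\C)CC/C=C(\C)CC/C=C(\C)CC/C=C(\C)CC/C=C(\C)CC/C=C(\C)CC/C=C(\C)CCC=C(C)C)c1O`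
F9 | step 5 | 4-amino-2-(all-E-decaprenyl)-6-methoxy-3-methylphenol | `COc1cc(N)c(C)c(C/C=C(\C)CC/C=C(\C)CC/C=C(\C)CC/C=C(\C)CC/C=C(\C)CC/C=C(\C)CC/C=C(\C)CC/C=C(\C)CC/C=C(\C)CCC=C(C)C)c1O`
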